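**Plan**

1. Retrosynthesis (labdane numbering): the C15 acetate and the C8–C17 bond are cut first (carbonylation of a C7=C8 enol triflate of a C8 ketone). Ring A is then cut at C3–C4 while a bond C4–C7 is drawn in its place.
2. This works because C4, the gem-dimethyl carbon, is 1,3 to C7 across ring B (through C5 and C6) and C7 is α to C8. Ring B with C4, its two methyls, the C10 methyl and the C8 oxygen is then the skeleton of verbenone, a bicyclo[3.1.1]heptenone whose cyclobutane bond C4–C7 is absent from the target.
3. Further cuts: C9–C11 (aldol condensation with a C11–C15 aldehyde) and C10–C1 (conjugate addition of a C1–C3 propargyl unit).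
4. Forward: ring B is bought as (1R,5R)-verbenone. C1–C3 is added at C10 and the side chain at C9 while the cyclobutane blocks C7. Lewis-acid cleavage of C4–C7 then gives a C4 cation that closes ring A on a (Z)-vinylsilane at C3, and a C7=C8 enolate. Hydrogenation, C7=C8 triflation, carbonylation to C17 and silyl-to-acetate exchange finish the target.
5. Stereochemistry: C5 from verbenone; C10 by addition anti to the gem-dimethyl bridge; C9 by protonation anti to the same bridge; the trans ring fusion is therefore fixed before ring A closes; C13 from methyl hydrogen (R)-3-methylglutarate.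

Key step: step 8

Remark: (1R,5R)-verbenone, tributyl(propa-1,2-dien-1-yl)stannane and methyl hydrogen (R)-3-methylglutarate are taken to be purchasable (the chiral ones enantiopure). Labdane numbering (ring A = C1–C5, C10; ring B = C5–C10) is used for every intermediate.

**Route**

Step 1
Reactants: 1 (1R,5R)-verbenone; 2 tributyl(propa-1,2-dien-1-yl)stannane
Product: 3 (1R,4R,5R)-4,6,6-trimethyl-4-(prop-2-yn-1-yl)bicyclo[3.1.1]heptan-2-one
Conditions: TiCl4, CH2Cl2, −78 °C; aq NaHCO3
Reagents that add atoms: none
Why: TiCl4 activates the enone and the allenylstannane adds through its terminal CH2 carbon in an SE2′ sense (Lewis-acid-promoted conjugate propargylation, a Hosomi–Sakurai-type addition); attack at C10 should come from the face opposite the gem-dimethyl bridge, so the C1 chain ends anti to C4 and the C10 methyl syn to it, as in the target.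

Step 2
Reactants: 3 (1R,4R,5R)-4,6,6-trimethyl-4-(prop-2-yn-1-yl)bicyclo[3.1.1]heptan-2-one
Product: 4 (1R,4R,5R)-4,6,6-trimethyl-4-[(2Z)-3-(triethylsilyl)prop-2-en-1-yl]bicyclo[3.1.1]heptan-2-one
Conditions: Et3SiH, [RuCl2(p-cymene)]2 (divalent ruthenium, 2.5 mol %), CH2Cl2, 40 °C
Reagents that add atoms: triethylsilane CC[SiH](CC)CC
Why: The arene ruthenium dichloride dimer should add Si–H across the terminal alkyne in a formal trans sense (ruthenium-catalysed trans-hydrosilylation), placing silicon on the terminal carbon C3 cis to the C1 methylene, which gives the (Z)-vinylsilane needed as the π-nucleophile for an endocyclic ring closure, while the hindered ketone is left alone.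

Step 3
Reactants: 5 methyl hydrogen (R)-3-methylglutarate
Product: 6 methyl (R)-5-hydroxy-3-methylpentanoate
Conditions: BH3·SMe2, THF, −10 °C to rt; H2O
Reagents that add atoms: none
Why: Borane reduces the free carboxylic acid through its acyloxyborane much faster than the methyl ester (chemoselective acid reduction), and the stereocentre that becomes C13 is not touched.

Step 4
Reactants: 6 methyl (R)-5-hydroxy-3-methylpentanoate
Product: 7 methyl (R)-5-[(tert-butyldiphenylsilyl)oxy]-3-methylpentanoate
Conditions: t-BuPh2SiCl, imidazole, DMF, rt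
Reagents that add atoms: tert-butyl(chloro)diphenylsilane CC(C)(C)[Si](Cl)(c1ccccc1)c1ccccc1
Why: Standard silylation of the primary alcohol; the bulky silyl ether is chosen to survive amide bases, SnCl4, hydrogenation and the carbonylation.

Step 5
Reactants: 7 methyl (R)-5-[(tert-butyldiphenylsilyl)oxy]-3-methylpentanoate
Product: 8 (R)-5-[(tert-butyldiphenylsilyl)oxy]-3-methylpentanal
Conditions: i-Bu2AlH, CH2Cl2, −78 °C; aq KNaC4H4O6
Reagents that add atoms: none
Why: Partial reduction of the methyl ester at low temperature should stop at the aluminium hemiacetal, which releases the aldehyde (C11) on work-up.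

Step 6
Reactants: 4 (1R,4R,5R)-4,6,6-trimethyl-4-[(2Z)-3-(triethylsilyl)prop-2-en-1-yl]bicyclo[3.1.1]heptan-2-one; 8 (R)-5-[(tert-butyldiphenylsilyl)oxy]-3-methylpentanal
Product: 12 (1R,4S,5S)-3-[(3S)-5-[(tert-butyldiphenylsilyl)oxy]-3-methylpentylidene]-4,6,6-trimethyl-4-[(2Z)-3-(triethylsilyl)prop-2-en-1-yl]bicyclo[3.1.1]heptan-2-one (C9=C11 geometry immaterial), via lithium enolate 9 (not isolated), via lithium aldolate 10 (not isolated), via aldol mesylate 11 (not isolated)
Conditions: LiN(i-Pr)2, THF, −78 °C; 8; MsCl, −78 to 0 °C; DBU, rt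
Reagents that add atoms: none
Why: C9 is the only enolisable position of 4 because C7 is a bridgehead, so the lithium enolate adds to aldehyde 8 (directed aldol reaction) and mesylation followed by E1cB elimination gives the C9=C11 enone; no stereocentre needs control here because C9 becomes sp2.

Step 7
Reactants: 12 the C9=C11 enone of step 6
Product: 14 (1R,3R,4S,5S)-3-[(3S)-5-[(tert-butyldiphenylsilyl)oxy]-3-methylpentyl]-4,6,6-trimethyl-4-[(2Z)-3-(triethylsilyl)prop-2-en-1-yl]bicyclo[3.1.1]heptan-2-one, via lithium enolate 13 (not isolated)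
Conditions: Li[HB(s-Bu)3], THF, −78 °C; AcOH, −78 °C
Reagents that add atoms: none
Why: The hindered borohydride should deliver hydride to C11 in a conjugate (1,4) reduction because the carbonyl is flanked by a bridgehead and a carbon next to a quaternary centre, and kinetic protonation of the enolate at C9 on the face opposite the gem-dimethyl bridge places the side chain syn to the C10 methyl, as in the target.

Step 8
Reactants: 14 the saturated bicyclic ketone of step 7
Product: 17 (5S,9R,10S,13S)-15-[(tert-butyldiphenylsilyl)oxy]-17-norlabd-2-en-8-one, via ring-opened zwitterion 15 (not isolated), via trichlorostannyl enolate 16 (not isolated)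
Conditions: SnCl4, 2,6-di-tert-butyl-4-methylpyridine, CH2Cl2, −78 to −20 °C; aq NaHCO3
Reagents that add atoms: none
Why: Proposed new method: SnCl4 binds the C8 carbonyl, and the strained cyclobutane bond C4–C7, which is α,β to that carbonyl and aligned with its π system, should break heterolytically to a C7=C8 tin enolate and the tertiary C4 cation (C7–C4 breaks rather than C7–C6 because only it gives a tertiary cation); the cation, held on C5 next to the C10 chain, is captured at the silicon-bearing C3 of the vinylsilane, and the β-silyl cation at C2 loses Et3Si to chloride to leave the C2=C3 alkene. The closest known reaction types are the Lewis-acid opening of nopinone-type cyclobutyl ketones, including cases where a tethered phenol oxygen captures the same tertiary cation to close a six-membered ring, and vinylsilane-terminated cation–olefin cyclisations; joining the two with a carbon terminator is the new element. Ring A closes in a 6-endo-trig mode with respect to the vinylsilane (both alkene carbons end in the ring), through a chair-like arrangement in which the C5 and C10 substituents are trans-diequatorial on ring B, and the (Z) geometry lets the C3–Si bond turn into line with the empty p orbital at C2 while C4 swings towards C1, so that silicon stabilises the cation as the bond forms and C4 takes the place of silicon in a cis ring alkene. No new stereocentre is formed: C4 becomes a non-stereogenic quaternary carbon, the trans ring fusion follows from C5 and C10 set earlier, and C9 is not enolised because the enolate forms towards C7. The step needs attack at C3 rather than C2 (silicon stabilises the cation β to it, whereas five-membered closure would give an unstabilised α-silyl cation) and cyclisation rather than proton loss from the C4 cation (elimination to an isopropenyl group is reversible under the Lewis acid, and the hindered pyridine suppresses protodesilylation). Aqueous work-up protonates the enolate at C7 to give the ketone.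

Step 9
Reactants: 17 (5S,9R,10S,13S)-15-[(tert-butyldiphenylsilyl)oxy]-17-norlabd-2-en-8-one
Product: 18 (5S,9R,10S,13S)-15-[(tert-butyldiphenylsilyl)oxy]-17-norlabdan-8-one
Conditions: H2 (1 atm), Pd/C, EtOAc, rt
Reagents that add atoms: none
Why: Heterogeneous hydrogenation should saturate the cis-disubstituted C2=C3 alkene left by the vinylsilane, while ketone and silyl ether are inert under these conditions.

Step 10
Reactants: 18 (5S,9R,10S,13S)-15-[(tert-butyldiphenylsilyl)oxy]-17-norlabdan-8-one
Product: 20 (5S,9R,10S,13S)-15-[(tert-butyldiphenylsilyl)oxy]-17-norlabd-7-en-8-yl trifluoromethanesulfonate, via potassium enolate 19 (not isolated)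
Conditions: KN(SiMe3)2, THF, −78 °C; PhNTf2, −78 to 0 °C
Reagents that add atoms: N-phenylbis(trifluoromethanesulfonimide) O=S(=O)(N(c1ccccc1)S(=O)(=O)C(F)(F)F)C(F)(F)F
Why: Kinetic deprotonation by the bulky amide should occur at the C7 methylene rather than at the hindered tertiary C9–H, and O-triflation of the enolate fixes the C7=C8 double bond and leaves C9 untouched.

Step 11
Reactants: 20 the C7=C8 enol triflate of step 10
Product: 21 (5S,9R,10S,13S)-15-[(tert-butyldiphenylsilyl)oxy]labd-7-en-17-oic acid
Conditions: CO (1 atm), Pd(OAc)2, PPh3, KOAc, DMF/H2O, rt to 50 °C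
Reagents that add atoms: carbon monoxide [C-]#[O+]; water O
Why: Oxidative addition of zerovalent palladium to the enol triflate, CO insertion and hydrolysis of the acylpalladium by water (palladium-catalysed hydroxycarbonylation) should install C17 as the conjugated carboxylic acid.

Step 12
Reactants: 21 (5S,9R,10S,13S)-15-[(tert-butyldiphenylsilyl)oxy]labd-7-en-17-oic acid
Product: 22 (5S,9R,10S,13S)-15-hydroxylabd-7-en-17-oic acid
Conditions: HF·pyridine, THF/pyridine, 0 °C to rt
Reagents that add atoms: none
Why: Fluoride cleaves the Si–O bond of the primary silyl ether, and the acid and the trisubstituted alkene are unaffected.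

Step 13
Reactants: 22 (5S,9R,10S,13S)-15-hydroxylabd-7-en-17-oic acid
Product: 23 (5S,9R,10S,13S)-15-acetoxylabd-7-en-17-oic acid (target)
Conditions: Ac2O, pyridine, DMAP, CH2Cl2, 0 °C to rt; aq NaHCO3
Reagents that add atoms: acetic anhydride CC(=O)OC(C)=O
Why: Acylation of the primary alcohol; any mixed anhydride formed at the carboxyl group is hydrolysed during the bicarbonate work-up, which should give the target.

**Compound list**

1 | (1R,5R)-verbenone | CC1=CC(=O)[C@@H]2C[C@H]1C2(C)C | starting material
2 | tributyl(propa-1,2-dien-1-yl)stannane | C=C=C[Sn](CCCC)(CCCC)CCCC | starting material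
3 | (1R,4R,5R)-4,6,6-trimethyl-4-(prop-2-yn-1-yl)bicyclo[3.1.1]heptan-2-one | C1C(=O)[C@@H]2C[C@@H](C2(C)C)[C@]1(C)CC#C | intermediate
4 | (1R,4R,5R)-4,6,6-trimethyl-4-[(2Z)-3-(triethylsilyl)prop-2-en-1-yl]bicyclo[3.1.1]heptan-2-one | C1C(=O)[C@@H]2C[C@@H](C2(C)C)[C@]1(C)C\C=C/[Si](CC)(CC)CC | intermediate
5 | methyl hydrogen (R)-3-methylglutarate | COC(=O)C[C@H](C)CC(=O)O | starting material
6 | methyl (R)-5-hydroxy-3-methylpentanoate | COC(=O)C[C@H](C)CCO | intermediate
7 | methyl (R)-5-[(tert-butyldiphenylsilyl)oxy]-3-methylpentanoate | COC(=O)C[C@H](C)CCO[Si](c1ccccc1)(c1ccccc1)C(C)(C)C | intermediate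
8 | (R)-5-[(tert-butyldiphenylsilyl)oxy]-3-methylpentanal | O=CC[C@H](C)CCO[Si](c1ccccc1)(c1ccccc1)C(C)(C)C | intermediate
9 | lithium enolate of 4 (C8=C9) | C1=C([O-])[C@@H]2C[C@@H](C2(C)C)[C@]1(C)C\C=C/[Si](CC)(CC)CC.[Li+] | intermediate
10 | lithium aldolate of 4 and 8 (alkoxide at C11; mixture at C9 and C11) | CC(C)(C)[Si](c1ccccc1)(c1ccccc1)OCC[C@@H](C)CC([O-])C1C(=O)[C@@H]2C[C@@H](C2(C)C)[C@]1(C)C\C=C/[Si](CC)(CC)CC.[Li+] | intermediate
11 | aldol mesylate (methanesulfonate at C11; mixture at C9 and C11) | CC(C)(C)[Si](c1ccccc1)(c1ccccc1)OCC[C@@H](C)CC(OS(C)(=O)=O)C1C(=O)[C@@H]2C[C@@H](C2(C)C)[C@]1(C)C\C=C/[Si](CC)(CC)CC | intermediate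
12 | (1R,4S,5S)-3-[(3S)-5-[(tert-butyldiphenylsilyl)oxy]-3-methylpentylidene]-4,6,6-trimethyl-4-[(2Z)-3-(triethylsilyl)prop-2-en-1-yl]bicyclo[3.1.1]heptan-2-one (C9=C11 geometry not fixed) | CC(C)(C)[Si](c1ccccc1)(c1ccccc1)OCC[C@@H](C)CC=C1C(=O)[C@@H]2C[C@@H](C2(C)C)[C@]1(C)C\C=C/[Si](CC)(CC)CC | intermediate
13 | lithium enolate of 14 (C8=C9) | CC(C)(C)[Si](c1ccccc1)(c1ccccc1)OCC[C@@H](C)CCC1=C([O-])[C@@H]2C[C@@H](C2(C)C)[C@]1(C)C\C=C/[Si](CC)(CC)CC.[Li+] | intermediate
14 | (1R,3R,4S,5S)-3-[(3S)-5-[(tert-butyldiphenylsilyl)oxy]-3-methylpentyl]-4,6,6-trimethyl-4-[(2Z)-3-(triethylsilyl)prop-2-en-1-yl]bicyclo[3.1.1]heptan-2-one (side chain syn to the gem-dimethyl bridge) | CC(C)(C)[Si](c1ccccc1)(c1ccccc1)OCC[C@@H](C)CC[C@H]1C(=O)[C@@H]2C[C@@H](C2(C)C)[C@]1(C)C\C=C/[Si](CC)(CC)CC | intermediate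
15 | ring-opened zwitterion (tertiary cation at C4, C7=C8 tetrachlorostannate enolate) | CC(C)(C)[Si](c1ccccc1)(c1ccccc1)OCC[C@@H](C)CC[C@H]1C(O[Sn-](Cl)(Cl)(Cl)Cl)=CC[C@@H]([C+](C)C)[C@]1(C)C\C=C/[Si](CC)(CC)CC | intermediate
16 | trichlorostannyl C7=C8 enolate of 17 | CC(C)(C)[Si](c1ccccc1)(c1ccccc1)OCC[C@@H](C)CC[C@H]1C(O[Sn](Cl)(Cl)Cl)=CC[C@H]2C(C)(C)C=CC[C@]12C | intermediate
17 | (5S,9R,10S,13S)-15-[(tert-butyldiphenylsilyl)oxy]-17-norlabd-2-en-8-one | CC(C)(C)[Si](c1ccccc1)(c1ccccc1)OCC[C@@H](C)CC[C@H]1C(=O)CC[C@H]2C(C)(C)C=CC[C@]12C | intermediate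
18 | (5S,9R,10S,13S)-15-[(tert-butyldiphenylsilyl)oxy]-17-norlabdan-8-one | CC(C)(C)[Si](c1ccccc1)(c1ccccc1)OCC[C@@H](C)CC[C@H]1C(=O)CC[C@H]2C(C)(C)CCC[C@]12C | intermediate
19 | potassium C7=C8 enolate of 18 | CC(C)(C)[Si](c1ccccc1)(c1ccccc1)OCC[C@@H](C)CC[C@H]1C([O-])=CC[C@H]2C(C)(C)CCC[C@]12C.[K+] | intermediate
20 | (5S,9R,10S,13S)-15-[(tert-butyldiphenylsilyl)oxy]-17-norlabd-7-en-8-yl trifluoromethanesulfonate | CC(C)(C)[Si](c1ccccc1)(c1ccccc1)OCC[C@@H](C)CC[C@H]1C(OS(=O)(=O)C(F)(F)F)=CC[C@H]2C(C)(C)CCC[C@]12C | intermediate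
21 | (5S,9R,10S,13S)-15-[(tert-butyldiphenylsilyl)oxy]labd-7-en-17-oic acid | CC(C)(C)[Si](c1ccccc1)(c1ccccc1)OCC[C@@H](C)CC[C@H]1C(C(=O)O)=CC[C@H]2C(C)(C)CCC[C@]12C | intermediate
22 | (5S,9R,10S,13S)-15-hydroxylabd-7-en-17-oic acid | OCC[C@@H](C)CC[C@H]1C(C(=O)O)=CC[C@H]2C(C)(C)CCC[C@]12C | intermediate
23 | (5S,9R,10S,13S)-15-acetoxylabd-7-en-17-oic acid | CC(=O)OCC[C@@H](C)CC[C@H]1C(C(=O)O)=CC[C@H]2C(C)(C)CCC[C@]12C | target

**Step count and risks**

Total steps: 13. Longest linear sequence: 11 (steps 3 to 13, from methyl hydrogen (R)-3-methylglutarate 5); the branch from verbenone 1 runs through 10 steps (1, 2 and 6 to 13).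

Steps most likely to fail:

1. Step 8. The C4 cation may lose a proton or take up chloride faster than the vinylsilane traps it, the vinylsilane may add to the activated C8 carbonyl or be protodesilylated, or ring opening may need a temperature at which the silyl ether suffers. Fallback (sets out from 14, returns at 17): the two events are uncoupled with known reactions. Acetolytic opening of the cyclobutane (BF3·OEt2, Zn(OAc)2, Ac2O, 0 °C), the established way to open nopinone-type ketones, should give the ring-opened C7=C8 enol acetate carrying a 2-acetoxypropan-2-yl group at C5 F1. Ionisation of this tertiary acetate (SnCl4, CH2Cl2, −78 °C), a conventional vinylsilane-terminated cation–olefin cyclisation, should close ring A to the C8 enol acetate of the ring-closed ketone F2. K2CO3 in MeOH then frees ketone 17.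

2. Step 1. The allenylstannane may react sluggishly at the hindered β,β-disubstituted position, add 1,2 to the carbonyl, or deliver the allenyl instead of the propargyl adduct. Fallback (sets out from 1, returns at 3): Hosomi–Sakurai allylation with the more nucleophilic allyltrimethylsilane (TiCl4, CH2Cl2, −78 °C), which has no such regiochemical ambiguity, should give (1R,4R,5R)-4,6,6-trimethyl-4-(prop-2-en-1-yl)bicyclo[3.1.1]heptan-2-one F3. Ozonolysis (O3, CH2Cl2, −78 °C; Me2S) gives 2-[(1R,2R,5R)-2,6,6-trimethyl-4-oxobicyclo[3.1.1]heptan-2-yl]acetaldehyde F4. Ohira–Bestmann alkynylation (dimethyl (1-diazo-2-oxopropyl)phosphonate, K2CO3, MeOH) of the aldehyde then gives alkyne 3.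

3. Step 7. Competing 1,2-reduction, poor facial control in the protonation, or later epimerisation at C9 (the side chain sits on the more hindered face of the bicycle) may erode the C9 configuration. Fallback (sets out from 12, returns at 18): enone 12 is carried unreduced through the SnCl4 ring opening and ring closure of step 8 to (5S,10S,13S)-15-[(tert-butyldiphenylsilyl)oxy]-17-norlabda-2,9(11)-dien-8-one F5. H2 over Pd/C then saturates C2=C3 and C9=C11 together, hydrogen adding to C9 from the α face opposite the axial C10 methyl, which should give 18 directly.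

**Further compounds**

F1 | step 8 | ring-opened C7=C8 enol acetate with a 2-acetoxypropan-2-yl group at C5 | CC(C)(C)[Si](c1ccccc1)(c1ccccc1)OCC[C@@H](C)CC[C@H]1C(OC(C)=O)=CC[C@@H](C(C)(C)OC(C)=O)[C@]1(C)C\C=C/[Si](CC)(CC)CC
F2 | step 8 | C8 enol acetate of 17 | CC(C)(C)[Si](c1ccccc1)(c1ccccc1)OCC[C@@H](C)CC[C@H]1C(OC(C)=O)=CC[C@H]2C(C)(C)C=CC[C@]12C
F3 | step 1 | (1R,4R,5R)-4,6,6-trimethyl-4-(prop-2-en-1-yl)bicyclo[3.1.1]heptan-2-one | C1C(=O)[C@@H]2C[C@@H](C2(C)C)[C@]1(C)CC=C
F4 | step 1 | 2-[(1R,2R,5R)-2,6,6-trimethyl-4-oxobicyclo[3.1.1]heptan-2-yl]acetaldehyde | C1C(=O)[C@@H]2C[C@@H](C2(C)C)[C@]1(C)CC=O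
F5 | step 7 | (5S,10S,13S)-15-[(tert-butyldiphenylsilyl)oxy]-17-norlabda-2,9(11)-dien-8-one | CC(C)(C)[Si](c1ccccc1)(c1ccccc1)OCC[C@@H](C)CC=C1C(=O)CC[C@H]2C(C)(C)C=CC[C@]12C
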